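**Retrosynthetic overview**
1. Target 31 ⇐ 30: the 4,5-oxirane is made last, by 2-OH-directed epoxidation of a Z C4=C5 olefin.
2. 30 ⇐ 29: the ten-membered carbocycle is closed by ring-closing metathesis at C4=C5; 29 ⇐ 24 by angeloylation, desilylation and A(1,3)-controlled OH-directed epoxidation of C1=C10.
3. 24 ⇐ 11 + 22: the key C7–C8 bond comes from an intermolecular zinc Barbier allylation of aldehyde 22 with bromobutenolide 11, which sets C7 and C8 and creates the α-methylene lactone.
4. 11 ⇐ acrolein + a silyl propargyl ether (lipase resolution sets C6; hydroalumination/iodination; carbonylative lactonisation). 22 ⇐ but-3-yn-1-ol (carboalumination; Keck methallylation sets C2).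
5. Ring order: butenolide (then γ-lactone) → 1,10-oxirane → ten-membered ring → 4,5-oxirane.

Assumption: the SMILES is read literally as (1R,2S,4R,5S,6S,7R,8S,10R), i.e. trans 1β,10α-epoxide, cis 4α,5α-epoxide, 2α-OH, 8α-angelate [(Z)-2-methylbut-2-enoate] and a 12,6α-lactone with H-7α; C1–C15 below are germacrane atom numbers.

**Route**

Step 1
Reactants: 1 tert-butyldimethyl(prop-2-yn-1-yloxy)silane; 2 prop-2-enal (acrolein)
Product: 5 rac-6-(tert-butyldimethylsilyloxy)hex-1-en-4-yn-3-yl acetate, via lithium acetylide 3 (not isolated), via lithium alkoxide 4 (not isolated)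
Conditions: n-BuLi, THF, −78 °C; 2, −78 °C; Ac2O, −78 °C to rt
Reagents that add atoms: acetic anhydride, CC(=O)OC(C)=O
Why: Acetylide 1,2-addition to the enal followed by in situ O-acetylation of the alkoxide gives the racemic ester for the enzymatic resolution, and the silyl ether is inert to both operations.

Step 2
Reactants: 5
Product: 6 (3R)-6-(tert-butyldimethylsilyloxy)hex-1-en-4-yn-3-ol
Conditions: Burkholderia cepacia lipase (Amano PS), pH 7 phosphate buffer/MTBE, 30 °C, stopped at about 45% conversion
Reagents that add atoms: none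
Why: Lipase-catalysed kinetic resolution by enantioselective hydrolysis (Kazlauskas rule, vinyl as the medium and the alkynyl chain as the large group) cleaves the R acetate preferentially and so sets the future C6 stereocentre, the S acetate being removed by chromatography.

Step 3
Reactants: 6
Product: 8 (3R,4Z)-6-(tert-butyldimethylsilyloxy)-5-iodohexa-1,4-dien-3-ol, via cyclic alkenylalanate 7 (not isolated)
Conditions: NaAlH2(OCH2CH2OCH3)2, THF, 0 °C; iodine, −78 to 0 °C; aqueous KNaC4H4O6/Na2S2O3
Reagents that add atoms: iodine, [I][I]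
Why: Hydroxyl-directed trans-hydroalumination of the propargylic alcohol puts aluminium on the distal alkyne carbon in a five-membered alanate and iodinolysis with retention gives the Z vinyl iodide with iodine cis to the carbinol, the cold quench suppressing loss of silyloxide to an allene and the carbinol centre being untouched.

Step 4
Reactants: 8
Product: 9 (5R)-3-[(tert-butyldimethylsilyloxy)methyl]-5-ethenylfuran-2(5H)-one
Conditions: PdCl2(PPh3)2 (5 mol%), CO (1 atm), K2CO3, THF, 25 °C
Reagents that add atoms: carbon monoxide, [C-]#[O+]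
Why: Palladium-catalysed carbonylative lactonisation (oxidative addition of zerovalent palladium to the vinyl iodide, CO insertion, capture of the acylpalladium by the cis hydroxyl) closes the butenolide with retention at the carbinol carbon, and room temperature with a heterogeneous base keeps the acidic C5 hydrogen of the 5-vinyl butenolide from epimerising.

Step 5
Reactants: 9
Product: 10 (5R)-5-ethenyl-3-(hydroxymethyl)furan-2(5H)-one
Conditions: 48% aqueous HF, MeCN, 0 °C
Reagents that add atoms: none
Why: Acidic desilylation frees the primary allylic alcohol without any base, so the base-labile 5-vinyl butenolide and its stereocentre survive.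

Step 6
Reactants: 10
Product: 11 (5R)-3-(bromomethyl)-5-ethenylfuran-2(5H)-one
Conditions: CBr4, PPh3, CH2Cl2, 0 °C
Reagents that add atoms: carbon tetrabromide, BrC(Br)(Br)Br
Why: The Appel reaction converts the primary allylic alcohol into the bromide by SN2 displacement of the oxyphosphonium group under neutral conditions that leave the lactone and its stereocentre alone.

Step 7
Reactants: 12 but-3-yn-1-ol
Product: 13 1-[(but-3-yn-1-yloxy)methyl]-4-methoxybenzene
Conditions: NaH, 4-methoxybenzyl chloride, Bu4NI (cat.), THF/DMF, 0 °C to rt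
Reagents that add atoms: 4-methoxybenzyl chloride, COc1ccc(CCl)cc1
Why: Williamson ether synthesis masks the future C8 oxygen as a PMB ether that can later be removed in the presence of a silyl ether.

Step 8
Reactants: 13
Product: 16 (2E)-5-[(4-methoxybenzyl)oxy]-3-methylpent-2-en-1-ol, via alkenyldimethylalane 14 (not isolated), via lithium alkenylaluminate 15 (not isolated)
Conditions: Me3Al, Cp2ZrCl2 (25 mol%), CH2Cl2, 0 °C to rt; solvent change to THF, n-BuLi, −78 °C; (CH2O)n, −78 °C to rt
Reagents that add atoms: trimethylaluminium, C[Al](C)C; paraformaldehyde (as formaldehyde), C=O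
Why: Negishi zirconium-catalysed carboalumination adds methyl and aluminium syn across the alkyne with full regiocontrol and the derived ate complex is hydroxymethylated with retention, which fixes the E trisubstituted C1=C10 olefin and brings in C14 and C2.

Step 9
Reactants: 16
Product: 17 (2E)-5-[(4-methoxybenzyl)oxy]-3-methylpent-2-enal
Conditions: MnO2 (activated), CH2Cl2, rt
Reagents that add atoms: none
Why: Selective allylic oxidation with MnO2 gives the enal without E/Z isomerisation or over-oxidation and does not touch the PMB ether.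

Step 10
Reactants: 17; 18 tributyl(2-methylprop-2-en-1-yl)stannane
Product: 19 (4S,5E)-8-[(4-methoxybenzyl)oxy]-2,6-dimethylocta-1,5-dien-4-ol
Conditions: (S)-BINOL (20 mol%), Ti(OiPr)4 (10 mol%), 4 Å molecular sieves, CH2Cl2, −20 °C, 72 h; aqueous NaHCO3
Reagents that add atoms: none
Why: Keck asymmetric allylation, in which the (S)-BINOL titanium Lewis acid exposes one enal face to the methallylstannane, gives the 1,2-adduct with the S carbinol (future C2, the same sense as other (S)-BINOL allylations in which the aldehyde substituent outranks the allyl group) and installs C3, C4 and C15.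

Step 11
Reactants: 19
Product: 20 tert-butyl{[(4S,5E)-8-[(4-methoxybenzyl)oxy]-2,6-dimethylocta-1,5-dien-4-yl]oxy}dimethylsilane
Conditions: TBSCl, imidazole, DMF, rt
Reagents that add atoms: tert-butyldimethylsilyl chloride, CC(C)(C)[Si](C)(C)Cl
Why: Silylation protects the C2 hydroxyl as a TBS ether that survives the oxidative PMB removal, the Barbier medium and the acylation.

Step 12
Reactants: 20
Product: 21 (3E,5S)-5-(tert-butyldimethylsilyloxy)-3,7-dimethylocta-3,7-dien-1-ol
Conditions: DDQ, CH2Cl2/pH 7 buffer (10:1), 0 °C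
Reagents that add atoms: none
Why: Oxidative PMB cleavage by DDQ (hydride abstraction, then hydrolysis of the oxocarbenium ion) is orthogonal to the TBS ether and spares the isolated olefins.

Step 13
Reactants: 21
Product: 22 (3E,5S)-5-(tert-butyldimethylsilyloxy)-3,7-dimethylocta-3,7-dienal
Conditions: Dess–Martin periodinane, NaHCO3 (solid buffer), CH2Cl2, 0 °C to rt; used at once
Reagents that add atoms: none
Why: Buffered Dess–Martin oxidation gives the β,γ-unsaturated aldehyde under neutral conditions, so the C1=C10 double bond does not migrate into conjugation before the coupling.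

Step 14
Reactants: 11; 22
Product: 24 (4R,5R)-5-ethenyl-4-[(1S,3E,5S)-5-(tert-butyldimethylsilyloxy)-1-hydroxy-3,7-dimethylocta-3,7-dien-1-yl]-3-methylideneoxolan-2-one, via allylzinc bromide 23 (not isolated)
Conditions: Zn (activated dust), THF/saturated aqueous NH4Cl, 0 °C to rt
Reagents that add atoms: none
Why: In this zinc Barbier carbonyl allylation the allylzinc from 11 attacks the aldehyde through its ring γ-carbon in a six-membered chair transition state, anti to the 5-vinyl group (7R, trans lactone) and with the ring-locked E-type allyl geometry and an equatorial aldehyde chain giving the anti 7,8 relationship (8S), while the double bond moves out to the α-methylene position.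

Step 15
Reactants: 24; 25 angelic acid, (2Z)-2-methylbut-2-enoic acid
Product: 27 (1S,3E,5S)-5-(tert-butyldimethylsilyloxy)-1-[(2R,3R)-2-ethenyl-4-methylidene-5-oxooxolan-3-yl]-3,7-dimethylocta-3,7-dien-1-yl (2Z)-2-methylbut-2-enoate, via mixed anhydride 26 (not isolated)
Conditions: 25, 2,4,6-trichlorobenzoyl chloride, Et3N, toluene, rt; then 24, 80 °C
Reagents that add atoms: none
Why: Yamaguchi-type esterification through the preformed 2,4,6-trichlorobenzoyl mixed anhydride, run without DMAP, acylates the hindered C8 alcohol with retention and without Z to E isomerisation of the angelate, and an excess of anhydride lets acylation outrun translactonisation to the 8,12-olide.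

Step 16
Reactants: 27
Product: 28 (1S,3E,5S)-1-[(2R,3R)-2-ethenyl-4-methylidene-5-oxooxolan-3-yl]-5-hydroxy-3,7-dimethylocta-3,7-dien-1-yl (2Z)-2-methylbut-2-enoate
Conditions: HF·pyridine, pyridine, THF, 0 °C to rt
Reagents that add atoms: none
Why: Buffered fluoride desilylation removes the allylic TBS ether without nucleophiles or strong base, so the α-methylene lactone and the angelate are untouched.

Step 17
Reactants: 28
Product: 29 (1S)-1-[(2R,3R)-2-ethenyl-4-methylidene-5-oxooxolan-3-yl]-2-{(2R,3R)-3-[(1S)-1-hydroxy-3-methylbut-3-en-1-yl]-2-methyloxiran-2-yl}ethyl (2Z)-2-methylbut-2-enoate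
Conditions: mCPBA (1.1 equiv), NaHCO3 (solid buffer), CH2Cl2, 0 °C
Reagents that add atoms: 3-chloroperoxybenzoic acid, OOC(=O)c1cccc(Cl)c1
Why: Hydroxyl-directed (Henbest) peracid epoxidation of the only electron-rich trisubstituted olefin, in which A(1,3) strain from the cis C14 methyl holds the C2–H bond in the olefin plane so that the hydrogen-bonded peracid is delivered to the face carrying the hydroxyl, gives the threo epoxy alcohol (1R,10R next to 2S) as a trans-epoxide.

Step 18
Reactants: 29
Product: 30 (1R,2S,4Z,6R,7R,8S,10R)-8-[(2Z)-2-methylbut-2-enoyloxy]-1,10-epoxy-2-hydroxygermacra-4,11(13)-dien-12,6-olide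
Conditions: second-generation Grubbs catalyst RuCl2(=CHPh)(H2IMes)(PCy3) (2 × 10 mol%), 1,4-benzoquinone (20 mol%), toluene (0.5 mM), 80 °C
Reagents that add atoms: none
Why: Ring-closing metathesis between the C6 vinyl group and the methallyl olefin closes the ten-membered ring at C4=C5 with loss of ethene and forms no stereocentre, the medium ring favouring the Z (ring-cis) trisubstituted olefin and the epoxide, free hydroxyl and the two electron-poor olefins being spectators.

Step 19
Reactants: 30
Product: 31 (1R,2S,4R,5S,6S,7R,8S,10R)-8-[(2Z)-2-methylbut-2-enoyloxy]-1,10:4,5-diepoxy-2-hydroxygermacr-11(13)-en-12,6-olide (CNP0388761.2)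
Conditions: VO(acac)2 (10 mol%), t-BuOOH (1.5 equiv, in decane), CH2Cl2, 0 °C to rt
Reagents that add atoms: tert-butyl hydroperoxide, CC(C)(C)OO
Why: Vanadium-catalysed homoallylic-hydroxyl-directed epoxidation delivers the peroxide oxygen from the vanadate ester of the 2α-hydroxyl to the same (α) face of the Z C4=C5 olefin, giving the cis 4R,5S epoxide while the exocyclic methylene and the angelate, being electron-poor and undirected, are not oxidised.

**Compound list**
1 | tert-butyldimethyl(prop-2-yn-1-yloxy)silane | C#CCO[Si](C)(C)C(C)(C)C | starting material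
2 | prop-2-enal (acrolein) | C=CC=O | starting material
3 | [3-(tert-butyldimethylsilyloxy)prop-1-yn-1-yl]lithium | [Li]C#CCO[Si](C)(C)C(C)(C)C | intermediate (not isolated)
4 | lithium 6-(tert-butyldimethylsilyloxy)hex-1-en-4-yn-3-olate, racemic | C=CC(O[Li])C#CCO[Si](C)(C)C(C)(C)C | intermediate (not isolated)
5 | rac-6-(tert-butyldimethylsilyloxy)hex-1-en-4-yn-3-yl acetate | C=CC(OC(C)=O)C#CCO[Si](C)(C)C(C)(C)C | intermediate
6 | (3R)-6-(tert-butyldimethylsilyloxy)hex-1-en-4-yn-3-ol | C=C[C@@H](O)C#CCO[Si](C)(C)C(C)(C)C | intermediate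
7 | sodium five-membered oxaaluminate from trans-hydroalumination of 6 (Al bound to the carbinol O and to the distal alkene carbon, two 2-methoxyethoxy ligands) | [Na+].COCCO[Al-]1(OCCOC)O[C@H](C=C)C=C1CO[Si](C)(C)C(C)(C)C | intermediate (not isolated)
8 | (3R,4Z)-6-(tert-butyldimethylsilyloxy)-5-iodohexa-1,4-dien-3-ol | C=C[C@@H](O)/C=C(\I)CO[Si](C)(C)C(C)(C)C | intermediate
9 | (5R)-3-[(tert-butyldimethylsilyloxy)methyl]-5-ethenylfuran-2(5H)-one | C=C[C@H]1OC(=O)C(CO[Si](C)(C)C(C)(C)C)=C1 | intermediate
10 | (5R)-5-ethenyl-3-(hydroxymethyl)furan-2(5H)-one | C=C[C@H]1OC(=O)C(CO)=C1 | intermediate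
11 | (5R)-3-(bromomethyl)-5-ethenylfuran-2(5H)-one | C=C[C@H]1OC(=O)C(CBr)=C1 | intermediate
12 | but-3-yn-1-ol | C#CCCO | starting material
13 | 1-[(but-3-yn-1-yloxy)methyl]-4-methoxybenzene | C#CCCOCc1ccc(OC)cc1 | intermediate
14 | dimethyl{(1E)-4-[(4-methoxybenzyl)oxy]-2-methylbut-1-en-1-yl}alane | C[Al](C)/C=C(\C)CCOCc1ccc(OC)cc1 | intermediate (not isolated)
15 | lithium butyl(dimethyl){(1E)-4-[(4-methoxybenzyl)oxy]-2-methylbut-1-en-1-yl}aluminate | [Li+].CCCC[Al-](C)(C)/C=C(\C)CCOCc1ccc(OC)cc1 | intermediate (not isolated)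
16 | (2E)-5-[(4-methoxybenzyl)oxy]-3-methylpent-2-en-1-ol | OC/C=C(\C)CCOCc1ccc(OC)cc1 | intermediate
17 | (2E)-5-[(4-methoxybenzyl)oxy]-3-methylpent-2-enal | O=C/C=C(\C)CCOCc1ccc(OC)cc1 | intermediate
18 | tributyl(2-methylprop-2-en-1-yl)stannane | C=C(C)C[Sn](CCCC)(CCCC)CCCC | starting material
19 | (4S,5E)-8-[(4-methoxybenzyl)oxy]-2,6-dimethylocta-1,5-dien-4-ol | COc1ccc(COCC/C(C)=C/[C@@H](O)CC(C)=C)cc1 | intermediate
20 | tert-butyl{[(4S,5E)-8-[(4-methoxybenzyl)oxy]-2,6-dimethylocta-1,5-dien-4-yl]oxy}dimethylsilane | COc1ccc(COCC/C(C)=C/[C@@H](O[Si](C)(C)C(C)(C)C)CC(C)=C)cc1 | intermediate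
21 | (3E,5S)-5-(tert-butyldimethylsilyloxy)-3,7-dimethylocta-3,7-dien-1-ol | OCC/C(C)=C/[C@@H](O[Si](C)(C)C(C)(C)C)CC(C)=C | intermediate
22 | (3E,5S)-5-(tert-butyldimethylsilyloxy)-3,7-dimethylocta-3,7-dienal | O=CC/C(C)=C/[C@@H](O[Si](C)(C)C(C)(C)C)CC(C)=C | intermediate
23 | bromo{[(5R)-5-ethenyl-2-oxo-2,5-dihydrofuran-3-yl]methyl}zinc | C=C[C@H]1OC(=O)C(C[Zn]Br)=C1 | intermediate (not isolated)
24 | (4R,5R)-5-ethenyl-4-[(1S,3E,5S)-5-(tert-butyldimethylsilyloxy)-1-hydroxy-3,7-dimethylocta-3,7-dien-1-yl]-3-methylideneoxolan-2-one | C=C1C(=O)O[C@H](C=C)[C@H]1[C@@H](O)C/C(C)=C/[C@@H](O[Si](C)(C)C(C)(C)C)CC(C)=C | intermediate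
25 | angelic acid, (2Z)-2-methylbut-2-enoic acid | C/C=C(/C)C(=O)O | starting material
26 | (2Z)-2-methylbut-2-enoic 2,4,6-trichlorobenzoic anhydride | C/C=C(/C)C(=O)OC(=O)c1c(Cl)cc(Cl)cc1Cl | intermediate (not isolated)
27 | (1S,3E,5S)-5-(tert-butyldimethylsilyloxy)-1-[(2R,3R)-2-ethenyl-4-methylidene-5-oxooxolan-3-yl]-3,7-dimethylocta-3,7-dien-1-yl (2Z)-2-methylbut-2-enoate | C=C1C(=O)O[C@H](C=C)[C@H]1[C@@H](OC(=O)/C(C)=C\C)C/C(C)=C/[C@@H](O[Si](C)(C)C(C)(C)C)CC(C)=C | intermediate
28 | (1S,3E,5S)-1-[(2R,3R)-2-ethenyl-4-methylidene-5-oxooxolan-3-yl]-5-hydroxy-3,7-dimethylocta-3,7-dien-1-yl (2Z)-2-methylbut-2-enoate | C=C1C(=O)O[C@H](C=C)[C@H]1[C@@H](OC(=O)/C(C)=C\C)C/C(C)=C/[C@@H](O)CC(C)=C | intermediate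
29 | (1S)-1-[(2R,3R)-2-ethenyl-4-methylidene-5-oxooxolan-3-yl]-2-{(2R,3R)-3-[(1S)-1-hydroxy-3-methylbut-3-en-1-yl]-2-methyloxiran-2-yl}ethyl (2Z)-2-methylbut-2-enoate | C=C1C(=O)O[C@H](C=C)[C@H]1[C@@H](OC(=O)/C(C)=C\C)C[C@@]1(C)O[C@@H]1[C@@H](O)CC(C)=C | intermediate
30 | (1R,2S,4Z,6R,7R,8S,10R)-8-[(2Z)-2-methylbut-2-enoyloxy]-1,10-epoxy-2-hydroxygermacra-4,11(13)-dien-12,6-olide | C=C1C(=O)O[C@H]2[C@H]1[C@@H](OC(=O)/C(C)=C\C)C[C@@]1(C)O[C@@H]1[C@@H](O)C/C(C)=C\2 | intermediate
31 | (1R,2S,4R,5S,6S,7R,8S,10R)-8-[(2Z)-2-methylbut-2-enoyloxy]-1,10:4,5-diepoxy-2-hydroxygermacr-11(13)-en-12,6-olide (CNP0388761.2) | C=C1C(=O)O[C@H]2[C@H]1[C@@H](OC(=O)/C(C)=C\C)C[C@@]1(C)O[C@@H]1[C@@H](O)C[C@@]1(C)O[C@@H]21 | target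

**Totals and risks**
Total step count: 19. Longest linear sequence: 13 steps (12 → 31, steps 7–13 and 14–19). The branch to 11 is 6 steps.

Steps most likely to fail, each with a fallback:

Step 14 (Barbier coupling). The β,γ-unsaturated aldehyde 22 can isomerise, and the closed transition state may be eroded in the aqueous medium, giving the C8 epimer. The fallback sets out from 11 and 22, which are coupled with In powder in THF/water. Whatever share of the C8 epimer is formed, the 8-epi alcohol F1, is separated and esterified with 25 under Mitsunobu conditions (PPh3, diisopropyl azodicarboxylate, toluene, 0 °C). This inverts C8 and gives 27 directly, where the route is rejoined; for that material it replaces step 15.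

Step 18 (ring-closing metathesis to a ten-membered ring with a trisubstituted olefin). The trans-epoxide may hold the chain in a shape that resists closure, and dimers can form. The fallback sets out from 28 and closes the ring before the 1,10-oxirane is made. The same catalyst at high dilution converts the more flexible triene 28 into the macrocyclic dienol F2. Hydroxyl-directed epoxidation of its allylic C1=C10 bond (mCPBA, NaHCO3, CH2Cl2, −20 °C, under the same local A(1,3) control from the C14 methyl) then gives 30, where the route is rejoined.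

Step 19 (facial selectivity of the last epoxidation). The direction by the 2-hydroxyl depends on the ring conformation and is not assured. The fallback sets out from 30. N-Bromosuccinimide in THF/water gives the bromohydrin F3, with the bromonium ion on the face that electrophiles prefer and water opening at the tertiary C4 from the other face. Ag2O in CH2Cl2 then closes it by backside displacement at C5 to give 31. This places the oxirane on the face opposite to the one that direct oxidants attack, so it covers the case where step 19 gives the β-epoxide.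

**Further compounds**
F1 | step 14 | (4R,5R)-5-ethenyl-4-[(1R,3E,5S)-5-(tert-butyldimethylsilyloxy)-1-hydroxy-3,7-dimethylocta-3,7-dien-1-yl]-3-methylideneoxolan-2-one (8-epi-24) | C=C1C(=O)O[C@H](C=C)[C@H]1[C@H](O)C/C(C)=C/[C@@H](O[Si](C)(C)C(C)(C)C)CC(C)=C
F2 | step 18 | (1(10)E,2S,4Z,6R,7R,8S)-8-[(2Z)-2-methylbut-2-enoyloxy]-2-hydroxygermacra-1(10),4,11(13)-trien-12,6-olide | C=C1C(=O)O[C@H]2[C@H]1[C@@H](OC(=O)/C(C)=C\C)C/C(C)=C/[C@@H](O)C/C(C)=C\2
F3 | step 19 | 5β-bromo-4α-hydroxy bromohydrin of 30 (8α-angeloyloxy-5β-bromo-1β,10α-epoxy-2α,4α-dihydroxygermacr-11(13)-en-12,6α-olide) | C=C1C(=O)O[C@H]2[C@H]1[C@@H](OC(=O)/C(C)=C\C)C[C@@]1(C)O[C@@H]1[C@@H](O)C[C@@](C)(O)[C@@H]2Br
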